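**Retrosynthetic overview**
1. The last step closes both small rings at once (C7–C15 and O–C6, spongian numbering). Its substrate is a monocyclic C6-acid/C15-aldehyde, the seco compound from which the sponge is presumed to close the same two bonds (aldol, then lactonisation).
2. C14 carries the formyl group and is allylic, so it is left stereochemically free. The closure is run as a dynamic, catalyst-controlled aldol-lactonisation that fixes C14, C15 and C7 together.
3. Ring C comes from a Diels–Alder reaction of acrolein with a 1,2,3-trisubstituted diene. This places C8=C9 and only has to set C13.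
4. The diene comes from a Suzuki union of an (S)-1-iodovinyl ring-A piece with a (Z)-alkenylboronate made from pent-4-ynoic acid. In the ring-A piece, C10 is set by Cu-catalysed conjugate addition to 3-methylcyclohexenone and the gem-dimethyl group is made from its C=O.
5. Ring order: A (bought six-membered ring), then C (Diels–Alder), then cyclopentane and β-lactone in one final operation.

Assumption: spongian numbering is used (C6 lactone C=O, C7, C15 lactone CH–O, C8=C9, C10 quaternary, C13/C16 CH–CH2O, C14 ring-fusion CH); in steps 1 and 12 the catalyst antipode meant is the one that gives the drawn sense, and its (pseudo)enantiomer is taken if the sense turns out opposite.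

**Step 1**
Reactants: 1 3-methylcyclohex-2-en-1-one; 2 ethynyl(trimethyl)silane
Product: 4 (3S)-3-methyl-3-[1-(trimethylsilyl)ethenyl]cyclohexan-1-one, via vinylalane 3 (not isolated)
Conditions: 2, DIBAL-H, hexane/THF, 55 °C; then 1, chiral sulfonate-NHC·Ag complex (2.5 mol %), Cu(OTf)2 (5 mol %), THF, −15 → 22 °C; aq. Rochelle salt
Reagents that add atoms: none
Why: Hydroalumination puts Al on the Si-bearing carbon, and the NHC–Cu-catalysed enantioselective conjugate addition then transfers the α-silylvinyl group to one face of the enone, setting the quaternary C10 as S.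

**Step 2**
Reactants: 4 (3S)-3-methyl-3-[1-(trimethylsilyl)ethenyl]cyclohexan-1-one
Product: 5 (3S)-3-(1-iodoethenyl)-3-methylcyclohexan-1-one
Conditions: NIS, MeCN, 0 °C → rt, dark
Reagents that add atoms: N-iodosuccinimide, O=C1CCC(=O)N1I
Why: Iododesilylation (electrophilic ipso-substitution of a vinylsilane) swaps Si for I on a 1,1-disubstituted alkene, so no geometry has to be controlled and C10 is untouched.

**Step 3**
Reactants: 5 (3S)-3-(1-iodoethenyl)-3-methylcyclohexan-1-one
Product: 6 (1S)-1-(1-iodoethenyl)-1,3,3-trimethylcyclohexane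
Conditions: Me2Zn, TiCl4 (→ Me2TiCl2, 2.5 equiv), CH2Cl2, −40 °C → rt
Reagents that add atoms: dimethylzinc, C[Zn]C
Why: In the Reetz geminal dimethylation, Me2TiCl2 adds one methyl to C=O, the titanium alkoxide ionises to a tertiary cation that takes the second methyl, and the electron-poor vinyl iodide and C10 are spectators while the new carbon is not stereogenic.

**Step 4**
Reactants: 7 pent-4-ynoic acid
Product: 8 6-hydroxyhex-4-ynoic acid
Conditions: n-BuLi (2.1 equiv), THF, −78 → 0 °C; (CH2O)n, → rt; aq. HCl
Reagents that add atoms: paraformaldehyde (as formaldehyde), C=O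
Why: A carboxylate/acetylide dianion forms because the alkyne C–H is far more acidic than the α-CH2 of a carboxylate, and it is then hydroxymethylated.

**Step 5**
Reactants: 8 6-hydroxyhex-4-ynoic acid
Product: 9 benzyl 6-(benzyloxy)hex-4-ynoate
Conditions: BnOC(=NH)CCl3 (2.4 equiv), TfOH (5 mol %), CH2Cl2/cyclohexane, 0 °C → rt
Reagents that add atoms: benzyl 2,2,2-trichloroacetimidate, N=C(OCc1ccccc1)C(Cl)(Cl)Cl
Why: Acid-catalysed trichloroacetimidate benzylation protects the alcohol and the acid in one pot without base, so the alkyne cannot isomerise to an allene.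

**Step 6**
Reactants: 9 benzyl 6-(benzyloxy)hex-4-ynoate
Product: 10 benzyl (4Z)-6-(benzyloxy)-4-(4,4,5,5-tetramethyl-1,3,2-dioxaborolan-2-yl)hex-4-enoate
Conditions: B2pin2, CuCl (5 mol %), PCy3 (6 mol %), NaOt-Bu (10 mol %), BnOH (2 equiv), toluene, rt
Reagents that add atoms: bis(pinacolato)diboron, CC1(C)OB(OC1(C)C)B1OC(C)(C)C(C)(C)O1
Why: In this Cu-catalysed formal hydroboration (syn borylcupration, then protonolysis), Cu sits next to the electron-poor CH2OBn and boron goes to the distal carbon C8, giving the Z-boronate, while BnOH as proton source makes any ester exchange degenerate.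

**Step 7**
Reactants: 6 (1S)-1-(1-iodoethenyl)-1,3,3-trimethylcyclohexane; 10 benzyl (4Z)-6-(benzyloxy)-4-(pinacolboryl)hex-4-enoate
Product: 11 benzyl (4E)-6-(benzyloxy)-4-{1-[(1S)-1,3,3-trimethylcyclohexyl]ethenyl}hex-4-enoate
Conditions: Pd(OAc)2/SPhos (5/10 mol %), Cs2CO3, THF/H2O, 50 °C
Reagents that add atoms: none
Why: Suzuki–Miyaura coupling proceeds with retention at both sp2 carbons, so CH2OBn ends up trans to C9 (the "outside" diene position), and a bulky biarylphosphine is used because both partners are α-branched.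

**Step 8**
Reactants: 11 diene; 12 acrolein (prop-2-enal)
Product: 13 benzyl 3-{(5S,6S)-6-[(benzyloxy)methyl]-5-formyl-2-[(1S)-1,3,3-trimethylcyclohexyl]cyclohex-1-en-1-yl}propanoate
Conditions: (5R)-5-benzyl-2,2,3-trimethylimidazolidin-4-one·HCl (20 mol %), 12 (4 equiv), MeCN/H2O 95:5, 0 → 23 °C
Reagents that add atoms: none
Why: In this iminium-catalysed Diels–Alder reaction, the C14 and C9 substituents both steer Cβ of acrolein to the free CH2 terminus ("ortho/para"), the benzyl group of the (5R)-catalyst blocks the Cα Si face so C13 is formed S by Re attack in both the endo and the exo mode, and the endo rule gives the 13,14-cis (14S) adduct, whose C14 is corrected in step 12.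

**Step 9**
Reactants: 13 Diels–Alder aldehyde
Product: 15 benzyl 3-{(5S,6S)-6-[(benzyloxy)methyl]-5-[(butanoyloxy)methyl]-2-[(1S)-1,3,3-trimethylcyclohexyl]cyclohex-1-en-1-yl}propanoate, via aluminium alkoxide 14 (not isolated)
Conditions: DIBAL-H (1.05 equiv), CH2Cl2, −78 °C; then (PrCO)2O, pyridine, DMAP, −78 °C → rt
Reagents that add atoms: butyric anhydride, CCCC(=O)OC(=O)CCC
Why: This is a reductive acylation in which the aldehyde takes up one equivalent of DIBAL-H at −78 °C far faster than the benzyl ester, the aluminium alkoxide is acylated in situ under DMAP catalysis, and no stereocentre is touched.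

**Step 10**
Reactants: 15 butyrate
Product: 16 3-{(5S,6S)-5-[(butanoyloxy)methyl]-6-(hydroxymethyl)-2-[(1S)-1,3,3-trimethylcyclohexyl]cyclohex-1-en-1-yl}propanoic acid
Conditions: H2 (1 atm), Pd/C, EtOAc, rt
Reagents that add atoms: none
Why: Neutral hydrogenolysis removes the benzyl ether and the benzyl ester together, and the tetrasubstituted alkene flanked by a quaternary carbon and the butyrate are inert.

**Step 11**
Reactants: 16 hydroxy acid
Product: 17 3-{(5S,6S)-5-[(butanoyloxy)methyl]-6-formyl-2-[(1S)-1,3,3-trimethylcyclohexyl]cyclohex-1-en-1-yl}propanoic acid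
Conditions: Dess–Martin periodinane, CH2Cl2, 0 °C → rt; used crude
Reagents that add atoms: none
Why: Dess–Martin oxidation stops at the aldehyde, tolerates the free acid and is non-basic, so the β,γ-unsaturated aldehyde is not pushed into conjugation.

**Step 12**
Reactants: 17 aldehyde acid (13S,14S)
Product: 19 target, via C14-epimeric aldehyde acid 18 (not isolated)
Conditions: 2-chloro-1-methylpyridinium iodide (3 equiv), i-Pr2NEt (4 equiv), O-TMS-quinine (20 mol %), MeCN, 23 °C, slow addition of 17
Reagents that add atoms: none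
Why: Proposed new method: this is a dynamic kinetic version of the nucleophile-catalysed aldol-lactonisation of aldehyde acids (closest known chemistry: that reaction and its simple kinetic resolution), in which the amine base equilibrates 17 and 18 through the dienolate of the doubly activated C14–H (γ-protonation at C9, next to the quaternary C10, is too hindered to drain material into the conjugated enal), ring closure needs a pseudo-equatorial CHO so only 14R keeps CH2OCOPr equatorial, the C7 ammonium enolate then adds to the aldehyde face syn to H14 (anti to C13), only the cis aldolate can lactonise, and the cinchona catalyst is matched to this (7R,15S) mode and mismatched to closure of 14S, so C14 (R), C15 (S) and C7 (R) are set in one operation.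

**Compound list**
1 | 3-methylcyclohex-2-en-1-one | CC1=CC(=O)CCC1 | starting material
2 | ethynyl(trimethyl)silane | C#C[Si](C)(C)C | starting material
3 | diisobutyl[1-(trimethylsilyl)ethenyl]aluminium | C=C([Si](C)(C)C)[Al](CC(C)C)CC(C)C | intermediate
4 | (3S)-3-methyl-3-[1-(trimethylsilyl)ethenyl]cyclohexan-1-one | C=C([Si](C)(C)C)[C@@]1(C)CCCC(=O)C1 | intermediate
5 | (3S)-3-(1-iodoethenyl)-3-methylcyclohexan-1-one | C=C(I)[C@@]1(C)CCCC(=O)C1 | intermediate
6 | (1S)-1-(1-iodoethenyl)-1,3,3-trimethylcyclohexane | C=C(I)[C@@]1(C)CCCC(C)(C)C1 | intermediate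
7 | pent-4-ynoic acid | C#CCCC(=O)O | starting material
8 | 6-hydroxyhex-4-ynoic acid | OCC#CCCC(=O)O | intermediate
9 | benzyl 6-(benzyloxy)hex-4-ynoate | O=C(CCC#CCOCc1ccccc1)OCc1ccccc1 | intermediate
10 | benzyl (4Z)-6-(benzyloxy)-4-(pinacolboryl)hex-4-enoate | O=C(OCc1ccccc1)CC/C(B2OC(C)(C)C(C)(C)O2)=C\COCc1ccccc1 | intermediate
11 | benzyl (4E)-6-(benzyloxy)-4-{1-[(1S)-1,3,3-trimethylcyclohexyl]ethenyl}hex-4-enoate | O=C(OCc1ccccc1)CC/C(C(=C)[C@@]2(C)CCCC(C)(C)C2)=C\COCc1ccccc1 | intermediate
12 | acrolein | C=CC=O | starting material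
13 | Diels–Alder aldehyde (10S,13S,14S) | O=C[C@H]1CCC([C@@]2(C)CCCC(C)(C)C2)=C(CCC(=O)OCc2ccccc2)[C@H]1COCc1ccccc1 | intermediate
14 | diisobutylaluminium alkoxide of the C16 alcohol | CC(C)C[Al](CC(C)C)OC[C@H]1CCC([C@@]2(C)CCCC(C)(C)C2)=C(CCC(=O)OCc2ccccc2)[C@H]1COCc1ccccc1 | intermediate
15 | C16 butyrate, bis-benzyl protected | CCCC(=O)OC[C@H]1CCC([C@@]2(C)CCCC(C)(C)C2)=C(CCC(=O)OCc2ccccc2)[C@H]1COCc1ccccc1 | intermediate
16 | C15 hydroxy C6 acid | CCCC(=O)OC[C@H]1CCC([C@@]2(C)CCCC(C)(C)C2)=C(CCC(=O)O)[C@H]1CO | intermediate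
17 | seco aldehyde acid (13S,14S) | CCCC(=O)OC[C@H]1CCC([C@@]2(C)CCCC(C)(C)C2)=C(CCC(=O)O)[C@H]1C=O | intermediate
18 | seco aldehyde acid (13S,14R) | CCCC(=O)OC[C@H]1CCC([C@@]2(C)CCCC(C)(C)C2)=C(CCC(=O)O)[C@@H]1C=O | intermediate
19 | target (7R,10S,13S,14R,15S) | CCCC(=O)OC[C@H]1CCC([C@@]2(C)CCCC(C)(C)C2)=C2C[C@H]3C(=O)O[C@H]3[C@@H]21 | target

**Step count**
Total steps: 12. Longest linear sequence: 9 (steps 1–3 and 7–12).

**Steps most likely to fail**

Step 12 (dynamic aldol-lactonisation). C14 epimerisation may be too slow, or the aldehyde may drift into conjugation. The fallback sets out from 17 and returns at 19. It replaces the ammonium enolate by a metal thioester enolate. PhSH/EDC converts 17 into the S-phenyl thioester of the seco aldehyde acid F6. Soft enolisation with MgBr2·OEt2/i-Pr2NEt in CH2Cl2 also equilibrates C14. It gives a chelated intramolecular aldol whose cis magnesium aldolate closes onto the thioester on warming, expelling thiolate, to give 19.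

Step 8 (Diels–Alder of a twisted 2-alkyl-3-tert-alkyl diene). The iminium ion may not be electrophilic enough. The fallback sets out from 11 and returns at 15. Stereocontrol moves from the catalyst to a covalently bound auxiliary on a far more electrophilic, chelated dienophile. Diene 11 reacts with commercial (R)-3-acryloyl-4-benzyl-1,3-oxazolidin-2-one and Et2AlCl (CH2Cl2, −78 °C), with Cα Re attack anti to the benzyl group, to give the imide cycloadduct F4. LiBH4/MeOH removes the auxiliary reductively to give the primary C16 alcohol F5. Butyryl chloride/pyridine then gives 15.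

Step 3 (geminal dimethylation). The tertiary cation may eliminate instead of taking the second methyl. The fallback sets out from 3 and returns at 6. The gem-dimethyl group is bought rather than made, and the carbonyl is deleted. Alane 3 is added under the same Cu–NHC catalysis to commercial isophorone to give (3R)-3,5,5-trimethyl-3-[1-(trimethylsilyl)ethenyl]cyclohexan-1-one F1. TsNHNH2 gives its tosylhydrazone F2. Catecholborane, then NaOAc·3H2O in refluxing CHCl3, gives trimethyl{1-[(1S)-1,3,3-trimethylcyclohexyl]ethenyl}silane F3. NIS in MeCN gives 6.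

**Further compounds**
F1 | step 3 | (3R)-3,5,5-trimethyl-3-[1-(trimethylsilyl)ethenyl]cyclohexan-1-one | C=C([Si](C)(C)C)[C@@]1(C)CC(=O)CC(C)(C)C1
F2 | step 3 | tosylhydrazone of F1 | C=C([Si](C)(C)C)[C@@]1(C)CC(=NNS(=O)(=O)c2ccc(C)cc2)CC(C)(C)C1
F3 | step 3 | trimethyl{1-[(1S)-1,3,3-trimethylcyclohexyl]ethenyl}silane | C=C([Si](C)(C)C)[C@@]1(C)CCCC(C)(C)C1
F4 | step 8 | imide cycloadduct | O=C1OC[C@@H](Cc2ccccc2)N1C(=O)[C@H]1CCC([C@@]2(C)CCCC(C)(C)C2)=C(CCC(=O)OCc2ccccc2)[C@H]1COCc1ccccc1
F5 | step 8 | primary C16 alcohol | OC[C@H]1CCC([C@@]2(C)CCCC(C)(C)C2)=C(CCC(=O)OCc2ccccc2)[C@H]1COCc1ccccc1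
F6 | step 12 | S-phenyl thioester of the seco aldehyde acid | CCCC(=O)OC[C@H]1CCC([C@@]2(C)CCCC(C)(C)C2)=C(CCC(=O)Sc2ccccc2)[C@H]1C=O
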